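The numbers of this flask are those of an exercise; the flask was simulated.

At this reading the flask is new again, so the examination starts from its charges.

E 0.20 M; J 0.200 M; Z 45 mM (held); time 15 s

    Z ⇌ D, rate k1*(csat - [D]) (k1 = 0.0590 /s, csat = 45 mM)
    D + X → D.X (k2 = 6.25 /M/s)
    L ⇌ J.X, rate k3*(cs3 - [J.X]) while solid is left; crystals form when [J.X] > cs3 (cs3 = 0.18 M, k3 = 1.09 /s)
    J + X → J.X (k4 = 30.3 /M/s)
    E ⇌ X (K5 = 0.00286, k5 = 1.14 /s)

- for J.X the L are counted in
- as a solid, counted per litre of solution: L
- at the start none of D is dissolved
- run time (flask): 15 s

* amount of J.X and L together at 15 s, in percent of the E charged
* concentration of J.X in solution at 15 s, in percent of saturation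

Question: what becomes of X once it is made? Answer: with no D dissolved at the start, it has two ways out, and I weigh them per second. It falls back to E at 399 /s and goes on to J.X at 6.06 /s with J as charged. The way back is much faster, so E and X stay in balance (a pre-equilibrium), with X at about 0.286% of E.

Question: what number do you carry? Answer: the lifetime of E, here 57.7 s: one over the product of the balance constant of E and X, the rate constant of J + X, and the amount of J as charged.

Question: but J falls along with E, so does that lifetime hold? Answer: not as it stands. The two are charged equally and go one for one, so the lifetime stretches as they fall. For equal charges the part converted is the time over the time plus the lifetime, which gives me 20.6%.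

Question: and the side path through D? Answer: even with D at saturation, it takes X at 0.281 /s, far slower than J does, so I leave it out.

Question: do crystals form? Answer: my count gives 0.0413 M of J.X, less than the solubility of 0.18 M, so none form in my reckoning, and the solution stands at 22.9% of saturation.

The forecast says 20.3% (range 19.5% to 21%) and 22.6% (range 21.7% to 23.4%), a little lower than mine, holding that “no crystals form, L stays zero, and all the product remains in solution”.

The flask gives 20.3% and 22.6%, with L at 0%, inside both forecast ranges. Its small yield comes mainly from X falling back to E: with that way back removed, the flask reaches 97.4% instead of 20.3%. In this flask 15 s is 0.260 of the lifetime with J as charged. In the neighbour flask with 0.80 M of J, a pseudo-first-order case, the lifetime shortens to 14.4 s, and 1.04 lifetimes reckon to 64.7% of E converted with J held at its charge. That neighbour flask, its J down to 85.2% of its charge, holds J.X and L together at 59.2%.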